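The ring atoms are labelled C1 (CH with the pentenyl chain), C2 (quaternary), C3 (CHBr), C4, C5 and C6 (carbinol). Everything rests on cutting C4–C5. C3–Br and the C6 oxygen lie 1,4 across this CH2–CH2 bridge of the cyclohexane. That pattern is the signature of a 2-oxoalkyl radical added to a bromoalkene. One operation closes the ring 6-endo, keeps the bromine and sets C3. The planar bromoalkyl radical takes hydrogen on its axial face, so bromine ends equatorial beside quaternary C2, where substitution chemistry fails. The precursor is an acyclic bromomethyl ketone with a 1-bromovinyl group on C2. Its C1/C2 pair comes from an enantioselective Ireland–Claisen rearrangement.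

Key step: step 10

Assumption: (S)-(+)-linalool of high enantiomeric purity is bought.
Assumption: the sense of induction of the (S,S)-boron controller in step 7 is assigned by analogy, and its mirror image is equally accessible.

Step 1
Reactants: 1 (3-bromopropoxy)(tert-butyl)dimethylsilane; 2 ethyl but-2-ynoate
Product: 5 ethyl (Z)-2-bromo-6-(tert-butyldimethylsilyloxy)-3-methylhex-2-enoate, via Grignard reagent 3 (not isolated), via alkenylcopper adduct 4 (not isolated)
Conditions: 1, Mg, THF; CuBr·SMe2, −40 °C; 2, −78 °C; NBS, −78 °C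
Reagents that add atoms: N-bromosuccinimide, O=C1CCC(=O)N1Br
Why: Syn-carbocupration of the ynoate places the new chain and copper cis, and bromination of the alkenylcopper at −78 °C goes with retention, so the tetrasubstituted alkene should form with Br cis to the chain and methyl cis to the ester (carbocupration–halogenation).

Step 2
Reactants: 5 ethyl (Z)-2-bromo-6-(tert-butyldimethylsilyloxy)-3-methylhex-2-enoate
Product: 6 (Z)-2-bromo-6-(tert-butyldimethylsilyloxy)-3-methylhex-2-en-1-ol
Conditions: iBu2AlH (2.2 equiv), CH2Cl2, −78 to 0 °C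
Reagents that add atoms: none
Why: 1,2-Reduction of the enoate by the aluminium hydride leaves the C–Br bond, the silyl ether and the alkene geometry untouched (ester reduction).

Step 3
Reactants: 7 (S)-(+)-linalool
Product: 8 (3S)-3,7-dimethyl-3-(triethylsilyloxy)octa-1,6-diene
Conditions: Et3SiOTf, 2,6-lutidine, CH2Cl2, 0 °C
Reagents that add atoms: triethylsilyl triflate, CC[Si](CC)(CC)OS(=O)(=O)C(F)(F)F
Why: Silylation with a silyl triflate masks the hindered tertiary allylic alcohol without touching its stereocentre, which becomes the side-chain carbinol centre of the target.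

Step 4
Reactants: 8 (3S)-3,7-dimethyl-3-(triethylsilyloxy)octa-1,6-diene
Product: 10 (4S)-4-methyl-4-(triethylsilyloxy)hex-5-enoic acid, via aldehyde 9 (not isolated)
Conditions: O3 (1 equiv), MeCN–H2O, 0 °C; then NaClO2, NaH2PO4, 0 °C to rt
Reagents that add atoms: ozone, [O-][O+]=O; sodium chlorite, [Na+].[O-]Cl=O
Why: Ozone attacks the electron-rich trisubstituted alkene far faster than the hindered vinyl group, and the aldehyde is oxidised in the same flask (ozonolysis followed by chlorite oxidation).

Step 5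
Reactants: 10 (4S)-4-methyl-4-(triethylsilyloxy)hex-5-enoic acid
Product: 12 (5S)-1-diazo-5-methyl-5-(triethylsilyloxy)hept-6-en-2-one, via mixed anhydride 11 (not isolated)
Conditions: iBuOCOCl, N-methylmorpholine, THF, −15 °C; CH2N2, Et2O, 0 °C
Reagents that add atoms: diazomethane, C=[N+]=[N-]
Why: Acylation of diazomethane by the mixed carbonic anhydride is the first half of an Arndt–Eistert homologation and runs under neutral conditions that spare the silyl ether.

Step 6
Reactants: 12 (5S)-1-diazo-5-methyl-5-(triethylsilyloxy)hept-6-en-2-one; 6 (Z)-2-bromo-6-(tert-butyldimethylsilyloxy)-3-methylhex-2-en-1-ol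
Product: 14 (Z)-2-bromo-6-(tert-butyldimethylsilyloxy)-3-methylhex-2-en-1-yl (5S)-5-methyl-5-(triethylsilyloxy)hept-6-enoate, via ketene 13 (not isolated)
Conditions: AgOCOPh (cat.), Et3N, THF, rt, dark
Reagents that add atoms: none
Why: The silver-catalysed Wolff rearrangement gives a ketene that alcohol 6 traps, so the one-carbon homologation and the union of the two fragments happen in one step.

Step 7
Reactants: 14 (Z)-2-bromo-6-(tert-butyldimethylsilyloxy)-3-methylhex-2-en-1-yl (5S)-5-methyl-5-(triethylsilyloxy)hept-6-enoate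
Product: 16 (2S,3S)-4-bromo-3-[3-(tert-butyldimethylsilyloxy)propyl]-3-methyl-2-[(3S)-3-methyl-3-(triethylsilyloxy)pent-4-en-1-yl]pent-4-enoic acid, via boron ketene acetal 15 (not isolated)
Conditions: (S,S)-N,N′-(1,2-diphenylethane-1,2-diyl)bis[3,5-bis(trifluoromethyl)benzenesulfonamide], BBr3, CH2Cl2, then evaporation; 14, iPr2NEt, CH2Cl2, −78 to 4 °C; aqueous work-up
Reagents that add atoms: none
Why: In the Ireland–Claisen rearrangement of the Z(O)-boron ketene acetal, the chair transition state holds the C1 chain and the silyloxypropyl group (trans to the CH2O carbon) pseudo-equatorial, which should give the required C1/C2 relation, while the twofold-symmetric diazaborolidine shields one enolate face and sets the absolute configuration of both centres.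

Step 8
Reactants: 16 (2S,3S)-4-bromo-3-[3-(tert-butyldimethylsilyloxy)propyl]-3-methyl-2-[(3S)-3-methyl-3-(triethylsilyloxy)pent-4-en-1-yl]pent-4-enoic acid
Product: 18 the N-methoxy-N-methylamide of acid 16 (same 2S,3S and 3S centres), via acylimidazole 17 (not isolated)
Conditions: 1,1′-carbonyldiimidazole, CH2Cl2, rt; MeNH(OMe)·HCl, 40 °C
Reagents that add atoms: N,O-dimethylhydroxylamine hydrochloride, CNOC.Cl
Why: Amide formation through the acylimidazole needs no strong base, so the C1 stereocentre next to the carbonyl group should be kept.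

Step 9
Reactants: 18 the N-methoxy-N-methylamide of acid 16
Product: 19 (3S,4S)-1,5-dibromo-4-[3-(tert-butyldimethylsilyloxy)propyl]-4-methyl-3-[(3S)-3-methyl-3-(triethylsilyloxy)pent-4-en-1-yl]hex-5-en-2-one
Conditions: CH2Br2, MeLi·LiBr, THF–Et2O, −78 °C
Reagents that add atoms: dibromomethane, BrCBr
Why: The carbenoid LiCH2Br, made in the presence of the amide, is acylated once because the chelated tetrahedral adduct survives until work-up, and at −78 °C the alkenyl bromide and C1 stay untouched (carbenoid acylation of an N-methoxy-N-methylamide).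

Step 10
Reactants: 19 (3S,4S)-1,5-dibromo-4-[3-(tert-butyldimethylsilyloxy)propyl]-4-methyl-3-[(3S)-3-methyl-3-(triethylsilyloxy)pent-4-en-1-yl]hex-5-en-2-one
Product: 20 (2S,3S,4S)-4-bromo-3-[3-(tert-butyldimethylsilyloxy)propyl]-3-methyl-2-[(3S)-3-methyl-3-(triethylsilyloxy)pent-4-en-1-yl]cyclohexan-1-one
Conditions: Ru(bpy)3Cl2 (cat.), diethyl 2,6-dimethyl-1,4-dihydropyridine-3,5-dicarboxylate, iPr2NEt, DMF (high dilution), blue LED, rt
Reagents that add atoms: none
Why: Proposed new method: the reduced photocatalyst transfers one electron only to the C–Br bond next to the carbonyl group, the 2-oxoalkyl radical at C5 adds to the CH2 end (C4) of the bromoalkene, and the planar C3 radical, which still carries bromine, is quenched by hydrogen-atom transfer from the dihydropyridine. The closest known reaction types are the tin-free photoredox reductive cyclisation of α-bromocarbonyl compounds and the 6-endo halogen-atom-transfer cyclisation of 1-halohex-5-en-2-ones; what has not been shown is a 1-bromovinyl acceptor that keeps its bromine as a stereodefined secondary bromide. The single ring closes 6-endo-trig, because a carbonyl group inside the forming ring disfavours the 5-exo geometry and C3 is fully substituted (Br and quaternary C2). C3 is the only new stereocentre: in the chair with the C1 chain and the silyloxypropyl group equatorial, the axial C2 methyl blocks the upper face, so hydrogen should arrive axially from below and bromine become equatorial, cis to the C2 methyl. Chemoselectivity rests on reduction potentials (alkenyl and secondary alkyl bromides are inert) and on the saturated C2 chain, since a 4-methylpent-3-enyl group would trap the C3 radical by 5-exo closure, whereas the distant vinyl group could only close seven- or eight-membered rings. C1 and C2 are not touched.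

Step 11
Reactants: 20 (2S,3S,4S)-4-bromo-3-[3-(tert-butyldimethylsilyloxy)propyl]-3-methyl-2-[(3S)-3-methyl-3-(triethylsilyloxy)pent-4-en-1-yl]cyclohexan-1-one
Product: 21 (1R,2S,3S,4S)-4-bromo-3-[3-(tert-butyldimethylsilyloxy)propyl]-1,3-dimethyl-2-[(3S)-3-methyl-3-(triethylsilyloxy)pent-4-en-1-yl]cyclohexan-1-ol
Conditions: MeLi, CeCl3, THF, −78 °C
Reagents that add atoms: methyllithium, [Li]C
Why: The weakly basic organocerium reagent adds 1,2 without enolisation, and the axial C2 methyl blocks the axial approach to C6, so methyl should enter equatorially and leave the axial hydroxyl of the target (organocerium carbonyl addition).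

Step 12
Reactants: 21 (1R,2S,3S,4S)-4-bromo-3-[3-(tert-butyldimethylsilyloxy)propyl]-1,3-dimethyl-2-[(3S)-3-methyl-3-(triethylsilyloxy)pent-4-en-1-yl]cyclohexan-1-ol
Product: 22 (1R,2S,3S,4S)-4-bromo-2-[(3S)-3-hydroxy-3-methylpent-4-en-1-yl]-3-(3-hydroxypropyl)-1,3-dimethylcyclohexan-1-ol
Conditions: Bu4NF, THF, rt to 40 °C
Reagents that add atoms: none
Why: Fluoride cleaves both silyl ethers, and the equatorial bromide has no antiperiplanar hydrogen and a shielded rear side, so it should resist elimination and substitution (fluoride desilylation).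

Step 13
Reactants: 22 (1R,2S,3S,4S)-4-bromo-2-[(3S)-3-hydroxy-3-methylpent-4-en-1-yl]-3-(3-hydroxypropyl)-1,3-dimethylcyclohexan-1-ol
Product: 23 3-{(1S,2S,3R,6S)-6-bromo-3-hydroxy-2-[(3S)-3-hydroxy-3-methylpent-4-en-1-yl]-1,3-dimethylcyclohexyl}propanal
Conditions: TEMPO (cat.), PhI(OAc)2, CH2Cl2, rt
Reagents that add atoms: none
Why: The oxoammonium oxidation acts only on the primary alcohol, because the two tertiary alcohols cannot be oxidised and the conditions do not transpose the allylic one.

Step 14
Reactants: 23 3-{(1S,2S,3R,6S)-6-bromo-3-hydroxy-2-[(3S)-3-hydroxy-3-methylpent-4-en-1-yl]-1,3-dimethylcyclohexyl}propanal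
Product: 24 (1R,2S,3S,4S)-4-bromo-2-[(3S)-3-hydroxy-3-methylpent-4-en-1-yl]-1,3-dimethyl-3-(4-methylpent-3-en-1-yl)cyclohexan-1-ol
Conditions: iPrPPh3I, nBuLi, THF, 0 °C (excess ylide); 23, −78 °C to rt
Reagents that add atoms: isopropyltriphenylphosphonium iodide, CC(C)[P+](c1ccccc1)(c1ccccc1)c1ccccc1.[I-]
Why: Wittig olefination with the isopropylidene ylide completes the 4-methylpent-3-enyl chain without an E/Z question, and the excess ylide only deprotonates the two alcohols reversibly.

Compound list
1 | (3-bromopropoxy)(tert-butyl)dimethylsilane | CC(C)(C)[Si](C)(C)OCCCBr | starting material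
2 | ethyl but-2-ynoate | CCOC(=O)C#CC | starting material
3 | [3-(tert-butyldimethylsilyloxy)propyl]magnesium bromide | CC(C)(C)[Si](C)(C)OCCC[Mg]Br | intermediate
4 | ethyl 2-cuprio-6-(tert-butyldimethylsilyloxy)-3-methylhex-2-enoate (Cu cis to the silyloxypropyl chain) | CCOC(=O)/C([Cu])=C(\C)CCCO[Si](C)(C)C(C)(C)C | intermediate
5 | ethyl (Z)-2-bromo-6-(tert-butyldimethylsilyloxy)-3-methylhex-2-enoate | CCOC(=O)/C(Br)=C(\C)CCCO[Si](C)(C)C(C)(C)C | intermediate
6 | (Z)-2-bromo-6-(tert-butyldimethylsilyloxy)-3-methylhex-2-en-1-ol | OC/C(Br)=C(\C)CCCO[Si](C)(C)C(C)(C)C | intermediate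
7 | (S)-(+)-linalool, (3S)-3,7-dimethylocta-1,6-dien-3-ol | C=C[C@@](C)(O)CCC=C(C)C | starting material
8 | (3S)-3,7-dimethyl-3-(triethylsilyloxy)octa-1,6-diene | C=C[C@@](C)(O[Si](CC)(CC)CC)CCC=C(C)C | intermediate
9 | (4S)-4-methyl-4-(triethylsilyloxy)hex-5-enal | C=C[C@@](C)(O[Si](CC)(CC)CC)CCC=O | intermediate
10 | (4S)-4-methyl-4-(triethylsilyloxy)hex-5-enoic acid | C=C[C@@](C)(O[Si](CC)(CC)CC)CCC(=O)O | intermediate
11 | isobutyl carbonic anhydride of acid 10 | C=C[C@@](C)(O[Si](CC)(CC)CC)CCC(=O)OC(=O)OCC(C)C | intermediate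
12 | (5S)-1-diazo-5-methyl-5-(triethylsilyloxy)hept-6-en-2-one | C=C[C@@](C)(O[Si](CC)(CC)CC)CCC(=O)C=[N+]=[N-] | intermediate
13 | (5S)-5-methyl-5-(triethylsilyloxy)hepta-1,6-dien-1-one (ketene) | C=C[C@@](C)(O[Si](CC)(CC)CC)CCC=C=O | intermediate
14 | (Z)-2-bromo-6-(tert-butyldimethylsilyloxy)-3-methylhex-2-en-1-yl (5S)-5-methyl-5-(triethylsilyloxy)hept-6-enoate | C=C[C@@](C)(O[Si](CC)(CC)CC)CCCC(=O)OC/C(Br)=C(\C)CCCO[Si](C)(C)C(C)(C)C | intermediate
15 | Z(O)-boron ketene acetal of 14 with the (S,S)-diazaborolidine (C1 chain cis to O–B) | C=C[C@@](C)(O[Si](CC)(CC)CC)CC/C=C(\OB1N(S(=O)(=O)c2cc(cc(c2)C(F)(F)F)C(F)(F)F)[C@@H](c2ccccc2)[C@H](c2ccccc2)N1S(=O)(=O)c1cc(cc(c1)C(F)(F)F)C(F)(F)F)OC/C(Br)=C(\C)CCCO[Si](C)(C)C(C)(C)C | intermediate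
16 | (2S,3S)-4-bromo-3-[3-(tert-butyldimethylsilyloxy)propyl]-3-methyl-2-[(3S)-3-methyl-3-(triethylsilyloxy)pent-4-en-1-yl]pent-4-enoic acid | C=C[C@@](C)(O[Si](CC)(CC)CC)CC[C@@H]([C@](C)(CCCO[Si](C)(C)C(C)(C)C)C(Br)=C)C(=O)O | intermediate
17 | acylimidazole of acid 16 | C=C[C@@](C)(O[Si](CC)(CC)CC)CC[C@@H]([C@](C)(CCCO[Si](C)(C)C(C)(C)C)C(Br)=C)C(=O)n1ccnc1 | intermediate
18 | N-methoxy-N-methylamide of acid 16 | C=C[C@@](C)(O[Si](CC)(CC)CC)CC[C@@H]([C@](C)(CCCO[Si](C)(C)C(C)(C)C)C(Br)=C)C(=O)N(C)OC | intermediate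
19 | (3S,4S)-1,5-dibromo-4-[3-(tert-butyldimethylsilyloxy)propyl]-4-methyl-3-[(3S)-3-methyl-3-(triethylsilyloxy)pent-4-en-1-yl]hex-5-en-2-one | C=C[C@@](C)(O[Si](CC)(CC)CC)CC[C@@H]([C@](C)(CCCO[Si](C)(C)C(C)(C)C)C(Br)=C)C(=O)CBr | intermediate
20 | (2S,3S,4S)-4-bromo-3-[3-(tert-butyldimethylsilyloxy)propyl]-3-methyl-2-[(3S)-3-methyl-3-(triethylsilyloxy)pent-4-en-1-yl]cyclohexan-1-one | C=C[C@@](C)(O[Si](CC)(CC)CC)CC[C@H]1[C@](C)(CCCO[Si](C)(C)C(C)(C)C)[C@@H](Br)CCC1=O | intermediate
21 | (1R,2S,3S,4S)-4-bromo-3-[3-(tert-butyldimethylsilyloxy)propyl]-1,3-dimethyl-2-[(3S)-3-methyl-3-(triethylsilyloxy)pent-4-en-1-yl]cyclohexan-1-ol | C=C[C@@](C)(O[Si](CC)(CC)CC)CC[C@H]1[C@](C)(CCCO[Si](C)(C)C(C)(C)C)[C@@H](Br)CC[C@@]1(C)O | intermediate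
22 | (1R,2S,3S,4S)-4-bromo-2-[(3S)-3-hydroxy-3-methylpent-4-en-1-yl]-3-(3-hydroxypropyl)-1,3-dimethylcyclohexan-1-ol | C=C[C@@](C)(O)CC[C@H]1[C@](C)(CCCO)[C@@H](Br)CC[C@@]1(C)O | intermediate
23 | 3-{(1S,2S,3R,6S)-6-bromo-3-hydroxy-2-[(3S)-3-hydroxy-3-methylpent-4-en-1-yl]-1,3-dimethylcyclohexyl}propanal | C=C[C@@](C)(O)CC[C@H]1[C@](C)(CCC=O)[C@@H](Br)CC[C@@]1(C)O | intermediate
24 | (1R,2S,3S,4S)-4-bromo-2-[(3S)-3-hydroxy-3-methylpent-4-en-1-yl]-1,3-dimethyl-3-(4-methylpent-3-en-1-yl)cyclohexan-1-ol | C=C[C@@](C)(O)CC[C@H]1[C@](C)(CCC=C(C)C)[C@@H](Br)CC[C@@]1(C)O | target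

Total step count: 14. Longest linear sequence: 12 steps (steps 3 to 14, from 7).

Steps most likely to fail

Step 10. Hydrogen may be transferred to the 2-oxoalkyl radical before the ring closes, or the hydrogen transfer to C3 may show too little facial bias. The fallback separates ring closure from hydrogen delivery and sets out from 19. A bromine-atom-transfer cyclisation is run without any hydrogen donor (CuBr, tris(2-pyridylmethyl)amine, AIBN, MeCN, 60 °C). This is a Kharasch-type addition of an α-bromoketone across a bromoalkene. It should give the geminal dibromide (2S,3S)-4,4-dibromo-3-[3-(tert-butyldimethylsilyloxy)propyl]-3-methyl-2-[(3S)-3-methyl-3-(triethylsilyloxy)pent-4-en-1-yl]cyclohexan-1-one F1. One bromine is then removed with (Me3Si)3SiH (1 equiv) and Et3B/air in toluene at −40 °C. This reduction passes through the same C3 radical, now at low temperature and with a bulky donor, and comes back to the route at 20.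

Step 7. The rearrangement onto the tetrasubstituted bromoalkene may be too slow at temperatures the boron ketene acetal tolerates, or the controller may discriminate the enolate faces weakly or in the wrong sense. The fallback gives up reagent control and sets out from 14. Treatment with LDA in THF–DMPU and Me3SiCl at −78 °C should give the trimethylsilyl ketene acetal of 14 (C1 chain cis to OSiMe3) F2. On warming and mild acidic work-up, F2 should rearrange through the same chair to 16 together with the (2R,3R)-diastereomer of acid 16 F3. The two acids are diastereomers because of the (S)-carbinol centre, so they are separated by chromatography. The route is rejoined at 16.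

Step 9. The carbenoid may decompose faster than it adds to the hindered amide. The fallback builds the bromomethyl ketone by electrophilic bromination and sets out from 18. MeMgBr (THF, 0 °C) should give the methyl ketone (3S,4S)-5-bromo-4-[3-(tert-butyldimethylsilyloxy)propyl]-4-methyl-3-[(3S)-3-methyl-3-(triethylsilyloxy)pent-4-en-1-yl]hex-5-en-2-one F4. Kinetic deprotonation at the methyl group (LiN(SiMe3)2, Me3SiCl, THF, −78 °C) should give its terminal trimethylsilyl enol ether F5. NBS at −78 °C brominates the enol ether faster than any alkene present, and the route is rejoined at 19.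

Further compounds
F1 | step 10 | (2S,3S)-4,4-dibromo-3-[3-(tert-butyldimethylsilyloxy)propyl]-3-methyl-2-[(3S)-3-methyl-3-(triethylsilyloxy)pent-4-en-1-yl]cyclohexan-1-one | C=C[C@@](C)(O[Si](CC)(CC)CC)CC[C@H]1[C@](C)(CCCO[Si](C)(C)C(C)(C)C)C(Br)(Br)CCC1=O
F2 | step 7 | trimethylsilyl ketene acetal of 14 (C1 chain cis to OSiMe3) | C=C[C@@](C)(O[Si](CC)(CC)CC)CC/C=C(\O[Si](C)(C)C)OC/C(Br)=C(\C)CCCO[Si](C)(C)C(C)(C)C
F3 | step 7 | (2R,3R)-diastereomer of acid 16 | C=C[C@@](C)(O[Si](CC)(CC)CC)CC[C@H]([C@@](C)(CCCO[Si](C)(C)C(C)(C)C)C(Br)=C)C(=O)O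
F4 | step 9 | (3S,4S)-5-bromo-4-[3-(tert-butyldimethylsilyloxy)propyl]-4-methyl-3-[(3S)-3-methyl-3-(triethylsilyloxy)pent-4-en-1-yl]hex-5-en-2-one | C=C[C@@](C)(O[Si](CC)(CC)CC)CC[C@@H]([C@](C)(CCCO[Si](C)(C)C(C)(C)C)C(Br)=C)C(C)=O
F5 | step 9 | terminal trimethylsilyl enol ether of F4 | C=C[C@@](C)(O[Si](CC)(CC)CC)CC[C@@H]([C@](C)(CCCO[Si](C)(C)C(C)(C)C)C(Br)=C)C(=C)O[Si](C)(C)C
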